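**Retrosynthetic overview**
1. Target 36 ⇐ (6R)-allylic alcohol 35 (SN2 chloride with inversion, last step) ⇐ macrocycle 32, whose ten-membered ring is closed at C3=C4 by ring-closing metathesis.
2. Metathesis triene 31 ⇐ γ-lactone (C8, C17) by intramolecular Reformatsky aldol of the C7 2-bromopropanoate 29 onto the C8 ketone.
3. Ketone 28 ⇐ C8–C9 union of the α-alkoxyorganolithium from stannane 14 (fragment A: C1–C3, C9–C15, C20) with Weinreb amide 25 (fragment B: C4–C8, C16).
4. Fragment A ⇐ catalytic asymmetric Diels–Alder reaction of diene 2 with enal 3 (sets C1, C10, C11), then C2 vinylation, directed reduction, directed epoxidation, Felkin stannylation; fragment B ⇐ diethyl D-tartrate (C6, C7).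
5. Ring order: cyclohexene (step 2) → epoxide (step 8) → γ-lactone (step 24) → ten-membered ring (step 25).

Assumption and convention: the given SMILES defines the absolute configuration; briarane locants are used for all intermediates (C1 quaternary ring carbon with methyl C15; C2 CH–O; C3=C4; C5=C16H2; C6; C7 lactone O; C8 OH; C9 CH–O; C10–C14 ring, methyl C20 on C11, O on C12, epoxide C13/C14; C17 with methyl C18; C19 lactone C=O), and β is the ring face carrying the C1 methyl.

This is a designed route and has not been run. The sense of induction of the chiral catalysts in steps 2 and 3 is assigned by analogy.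

**Fragment A**

Step 1
Reactants: 1 pent-1-en-3-one
Product: 2 (Z)-3-(tert-butyldimethylsilyloxy)penta-1,3-diene
Conditions: TBSOTf, Et3N, Et2O, 0 °C
Reagents that add atoms: tert-butyldimethylsilyl triflate, CC(C)(C)[Si](C)(C)OS(=O)(=O)C(F)(F)F
Why: Soft enolisation and O-silylation of the vinyl ketone (silyl dienol ether formation) gives the 2-silyloxydiene, the Z enol ether being favoured because the methyl group avoids the vinyl group.

Step 2
Reactants: 2 (Z)-silyloxydiene; 3 ethyl (E)-3-methyl-4-oxobut-2-enoate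
Product: 4 Diels–Alder adduct (1β-Me, 1α-CHO, 10β-CO2Et, 11β-Me, C12=C13 silyl enol ether)
Conditions: (R)-1-(2-methylphenyl)-3,3-diphenyltetrahydro-1H,3H-pyrrolo[1,2-c][1,3,2]oxazaborole·Tf2NH (20 mol %), CH2Cl2, −78 → −40 °C
Reagents that add atoms: none
Why: In this Lewis-acid-catalysed Diels–Alder reaction the enol-ether terminus C11 bonds to C10 (β to the boron-bound formyl group), the E dienophile places the C1 methyl and C10 ester cis, the formyl-exo/ester-endo transition state usual for α-methyl enals puts the C11 methyl on the same face, and the chiral oxazaborolidinium shields one enal face, so C1, C10 and C11 are set together.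

Step 3
Reactants: 4 Diels–Alder adduct
Product: 5 (2R)-allylic alcohol
Conditions: Zn(CH=CH2)2 (2 equiv), (+)-3-exo-morpholinoisoborneol (10 mol %), toluene, −20 → 0 °C; aq. NH4Cl
Reagents that add atoms: divinylzinc, C=C[Zn]C=C
Why: Amino-alcohol-catalysed organozinc 1,2-addition (Noyori–Oppolzer type) delivers vinyl under catalyst control to the Re face of the neopentyl aldehyde, giving the (2R) carbinol, while the ester and silyl enol ether do not react with the organozinc.

Step 4
Reactants: 5 (2R)-allylic alcohol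
Product: 6 C2 triethylsilyl ether
Conditions: TESOTf, 2,6-lutidine, CH2Cl2, −78 °C
Reagents that add atoms: triethylsilyl triflate, CC[Si](CC)(CC)OS(=O)(=O)C(F)(F)F
Why: Silyl ether formation with the reactive triflate protects the hindered secondary alcohol without touching the enol ether or any stereocentre.

Step 5
Reactants: 6 C2 triethylsilyl ether
Product: 7 primary alcohol (10β-CH2OH)
Conditions: i-Bu2AlH (2.5 equiv), CH2Cl2, −78 °C; aq. potassium sodium tartrate
Reagents that add atoms: none
Why: Hydride reduction of the ester with i-Bu2AlH gives the C9 primary alcohol needed as an internal hydride-delivery site, and silyl ethers, enol ether and alkenes are unaffected.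

Step 6
Reactants: 7 primary alcohol
Product: 8 enone (C12 ketone, C13=C14)
Conditions: Pd(OAc)2 (1.1 equiv), MeCN, 40 °C
Reagents that add atoms: none
Why: Saegusa–Ito oxidation (palladation of the silyl enol ether at C13 by divalent palladium, then β-hydride elimination from C14) gives the enone regiospecifically, and the epimerisable C11 methyl stays β because that isomer keeps both methyls equatorial with the C2 and C9 arms trans-diaxial.

Step 7
Reactants: 8 enone
Product: 9 12α-allylic alcohol
Conditions: Me4NBH(OAc)3, MeCN/AcOH (1:1), −30 °C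
Reagents that add atoms: none
Why: In this hydroxyl-directed 1,2-reduction (Saksena–Evans type) the axial C9 alkoxyborohydride delivers hydride intramolecularly to the β face of the C12 carbonyl, giving the equatorial 12α-alcohol trans to the C11 methyl, whereas the reagent does not reduce the enone intermolecularly.

Step 8
Reactants: 9 12α-allylic alcohol
Product: 10 13α,14α-epoxy diol
Conditions: mCPBA, NaHCO3, CH2Cl2, 0 °C
Reagents that add atoms: 3-chloroperbenzoic acid, OOC(=O)c1cccc(Cl)c1
Why: Henbest hydroxyl-directed epoxidation delivers oxygen syn to the allylic 12α-OH onto the cis-disubstituted ring alkene, setting C13 and C14, while the monosubstituted vinyl group reacts far more slowly.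

Step 9
Reactants: 10 epoxy diol
Product: 11 C9 aldehyde
Conditions: TEMPO (10 mol %), PhI(OAc)2, CH2Cl2, 25 °C
Reagents that add atoms: none
Why: Nitroxyl-catalysed (TEMPO) oxidation is selective for the primary alcohol over the hindered secondary epoxy alcohol and stops at the aldehyde without epimerising C10.

Step 10
Reactants: 11 C9 aldehyde
Product: 12 12α-triethylsilyl ether aldehyde
Conditions: TESCl, imidazole, DMF, 0 °C
Reagents that add atoms: chlorotriethylsilane, CC[Si](CC)(CC)Cl
Why: Imidazole-mediated silylation protects the remaining secondary alcohol under conditions too mild to enolise the aldehyde.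

Step 11
Reactants: 12 silyl ether aldehyde
Product: 14 fragment A (9S)-α-(2-methoxypropan-2-yloxy)stannane, via α-hydroxystannane 13 (not isolated)
Conditions: Bu3SnLi (from Bu3SnH, LiN(i-Pr)2), THF, −78 °C; aq. NH4Cl; then 2-methoxypropene, PPTS (cat.), CH2Cl2, 0 °C
Reagents that add atoms: tributylstannyllithium, [Li][Sn](CCCC)(CCCC)CCCC; 2-methoxypropene, COC(C)=C
Why: Felkin–Anh 1,2-addition of the bulky stannyl anion to the α-branched aldehyde (quaternary C1 anti to the nucleophile, C10–H on the side of the incoming nucleophile) sets C9, and immediate acid-catalysed ketalisation gives a Still-type α-alkoxystannane.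

**Fragment B**

Step 12
Reactants: 15 diethyl D-tartrate
Product: 16 mono-PMB ether
Conditions: Ag2O, 4-methoxybenzyl chloride, CH2Cl2, 25 °C
Reagents that add atoms: 4-methoxybenzyl chloride, COc1ccc(CCl)cc1
Why: Silver-oxide-mediated Williamson mono-etherification of the C2-symmetric diol (both hydroxyls equivalent, the first ether slowing the second) leaves both tartrate stereocentres untouched.

Step 13
Reactants: 16 mono-PMB ether
Product: 17 diol ester
Conditions: BH3·SMe2, NaBH4 (5 mol %), THF, 0 → 25 °C; MeOH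
Reagents that add atoms: none
Why: In Saito's chelation-controlled borane reduction the free α-hydroxyl binds borane and directs reduction of only the adjacent ester, giving the 1,2-diol.

Step 14
Reactants: 17 diol ester
Product: 18 acetonide ester
Conditions: Me2C(OMe)2, PPTS (cat.), CH2Cl2, 25 °C
Reagents that add atoms: 2,2-dimethoxypropane, COC(C)(C)OC
Why: Acid-catalysed transketalisation forms the five-membered acetonide of the terminal 1,2-diol.

Step 15
Reactants: 18 acetonide ester
Product: 19 Weinreb amide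
Conditions: MeNHOMe·HCl, i-PrMgCl, THF, −20 °C
Reagents that add atoms: N,O-dimethylhydroxylamine hydrochloride, CNOC.Cl
Why: Aminolysis of the ester by the chloromagnesium amide (Weinreb amide formation) proceeds at low temperature without epimerising the α-alkoxy centre.

Step 16
Reactants: 19 Weinreb amide
Product: 20 vinyl ketone
Conditions: CH2=CHMgBr, THF, −78 → 0 °C; cold 1 M HCl
Reagents that add atoms: vinylmagnesium bromide, C=C[Mg]Br
Why: In the Weinreb ketone synthesis the stable magnesium chelate stops addition at the ketone stage, and the cold acidic quench prevents conjugate addition of the released amine.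

Step 17
Reactants: 20 vinyl ketone
Product: 21 diene acetonide
Conditions: Ph3PCH3Br, KN(SiMe3)2, THF, −78 → 0 °C
Reagents that add atoms: methyltriphenylphosphonium bromide, C[P+](c1ccccc1)(c1ccccc1)c1ccccc1.[Br-]
Why: Wittig methylenation of the ketone carbonyl with the non-stabilised ylide converts the enone into the 2-substituted 1,3-diene (C5=C16) at a temperature too low to epimerise C6.

Step 18
Reactants: 21 diene acetonide
Product: 22 diene diol
Conditions: AcOH/H2O/THF (3:1:1), 40 °C
Reagents that add atoms: none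
Why: Acid-catalysed acetal hydrolysis frees the 1,2-diol while the PMB ether and the diene tolerate aqueous acetic acid.

Step 19
Reactants: 22 diene diol
Product: 23 α-hydroxy aldehyde
Conditions: TEMPO (10 mol %), PhI(OAc)2, CH2Cl2, 0 → 25 °C
Reagents that add atoms: none
Why: TEMPO-catalysed oxidation is selective for the primary over the secondary alcohol and gives the α-hydroxy aldehyde.

Step 20
Reactants: 23 α-hydroxy aldehyde
Product: 24 α-hydroxy acid
Conditions: NaClO2, NaH2PO4, 2-methylbut-2-ene, t-BuOH/H2O, 0 °C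
Reagents that add atoms: sodium chlorite, [Na+].[O-]Cl=O
Why: Pinnick oxidation converts the aldehyde into the acid under buffered conditions, with 2-methylbut-2-ene scavenging hypochlorite so the diene and PMB ether are spared.

Step 21
Reactants: 24 α-hydroxy acid
Product: 25 fragment B Weinreb amide
Conditions: MeNHOMe·HCl, 1-ethyl-3-(3-dimethylaminopropyl)carbodiimide hydrochloride, HOBt, N-methylmorpholine, CH2Cl2, 0 → 25 °C
Reagents that add atoms: N,O-dimethylhydroxylamine hydrochloride, CNOC.Cl
Why: Carbodiimide/HOBt amide coupling gives the Weinreb amide, the amine being far more nucleophilic than the unprotected α-hydroxyl.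

**Union and endgame**

Step 22
Reactants: 14 fragment A stannane; 25 fragment B Weinreb amide
Product: 28 ketone (6R,7S,9R), via α-alkoxyorganolithium 26 (not isolated), via chloromagnesium alkoxide 27 (not isolated)
Conditions: 14, n-BuLi, THF, −78 °C, 10 min; add 25 pre-treated with i-PrMgCl (1 equiv, THF, −78 °C); −78 → −40 °C; aq. NH4Cl
Reagents that add atoms: none
Why: Still tin–lithium exchange gives a configurationally stable α-alkoxyorganolithium that acylates the Weinreb amide with retention at C9 (Weinreb ketone synthesis), the pre-formed magnesium alkoxide masking the C7 hydroxyl and the chelated tetrahedral intermediate preventing over-addition.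

Step 23
Reactants: 28 ketone
Product: 29 C7 2-bromopropanoate
Conditions: 2-bromopropanoic acid (racemic), N,N'-diisopropylcarbodiimide, DMAP (cat.), CH2Cl2, −20 → 0 °C
Reagents that add atoms: 2-bromopropanoic acid, CC(Br)C(=O)O
Why: Steglich esterification of the only free hydroxyl under neutral conditions preserves the acid-labile ketal and the α-ketol stereocentres, and the epimeric bromide carbon converges in the next step.

Step 24
Reactants: 29 C7 2-bromopropanoate
Product: 31 γ-lactone triene (8R,17R), via samarium enolate 30 (not isolated)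
Conditions: SmI2 (2.5 equiv), THF, −78 °C; aq. NH4Cl
Reagents that add atoms: none
Why: In this intramolecular Reformatsky reaction divalent samarium reduces the C–Br bond and the resulting enolate adds to the C8 ketone through a chelated transition state with the bulky C9 branch trans to C6 and the C17 methyl trans to that branch, setting C8 and C17 and closing the lactone.

Step 25
Reactants: 31 γ-lactone triene
Product: 32 macrocycle (3Z)
Conditions: second-generation Grubbs catalyst, [1,3-bis(2,4,6-trimethylphenyl)imidazolidin-2-ylidene](benzylidene)dichloro(tricyclohexylphosphine)ruthenium (20 mol %), 1,4-benzoquinone (cat.), toluene (1 mM), 80 °C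
Reagents that add atoms: none
Why: Ring-closing metathesis of the C2 vinyl group with the terminal vinyl of the 2-substituted butadiene closes the ten-membered ring, ring strain strongly favouring the Z C3=C4 alkene and the 1,1-disubstituted C5=C16 alkene being too hindered to take part.

Step 26
Reactants: 32 macrocycle
Product: 33 triol
Conditions: PPTS, MeOH/CH2Cl2, 0 → 25 °C
Reagents that add atoms: none
Why: Mild acid-catalysed methanolysis (desilylation and transketalisation) removes both triethylsilyl ethers and the mixed ketal while the PMB ether, hindered epoxide and lactone survive.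

Step 27
Reactants: 33 triol
Product: 34 triacetate
Conditions: Ac2O, pyridine, DMAP (cat.), CH2Cl2, 25 °C
Reagents that add atoms: acetic anhydride, CC(=O)OC(C)=O
Why: DMAP-catalysed acetylation esterifies the three secondary alcohols (C2, C9, C12) whereas the tertiary C8 hydroxyl is too hindered to react.

Step 28
Reactants: 34 triacetate
Product: 35 (6R)-allylic alcohol
Conditions: DDQ, CH2Cl2/pH 7 phosphate buffer, 0 °C
Reagents that add atoms: none
Why: Oxidative PMB ether cleavage by DDQ (benzylic oxidation to the oxocarbenium ion, then hydrolysis) frees the C6 alcohol without affecting acetates, epoxide or diene.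

Step 29
Reactants: 35 (6R)-allylic alcohol
Product: 36 target CNP0274383.2
Conditions: Ph3P, Cl3CC(O)CCl3, CH2Cl2, −20 → 0 °C
Reagents that add atoms: hexachloroacetone, ClC(Cl)(Cl)C(=O)C(Cl)(Cl)Cl
Why: In the Magid (Appel-type) chlorination the alkoxyphosphonium ion is displaced by chloride in an SN2 process with inversion at C6 and without allylic transposition, giving the (6S) chloride.

**Compound list**

1 | pent-1-en-3-one (ethyl vinyl ketone) | CCC(=O)C=C | starting material
2 | (Z)-3-(tert-butyldimethylsilyloxy)penta-1,3-diene | C=C/C(O[Si](C)(C)C(C)(C)C)=C/C | intermediate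
3 | ethyl (E)-3-methyl-4-oxobut-2-enoate | O=C/C(C)=C/C(=O)OCC | starting material
4 | Diels–Alder adduct, ethyl (1S,2R,6S)-6-formyl-2,6-dimethyl-3-(tert-butyldimethylsilyloxy)cyclohex-3-ene-1-carboxylate (briarane: 1β-Me, 1α-CHO, 10β-CO2Et, 11β-Me, C12=C13 enol ether) | O=C[C@]1(C)[C@H]([C@@H](C)C(O[Si](C)(C)C(C)(C)C)=CC1)C(=O)OCC | intermediate
5 | (2R)-allylic alcohol: 4 with CHO converted into (R)-CH(OH)CH=CH2 | C=C[C@@H](O)[C@]1(C)[C@H]([C@@H](C)C(O[Si](C)(C)C(C)(C)C)=CC1)C(=O)OCC | intermediate
6 | C2 triethylsilyl ether of 5 | C=C[C@@H](O[Si](CC)(CC)CC)[C@]1(C)[C@H]([C@@H](C)C(O[Si](C)(C)C(C)(C)C)=CC1)C(=O)OCC | intermediate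
7 | primary alcohol: 6 with CO2Et reduced to 10β-CH2OH | C=C[C@@H](O[Si](CC)(CC)CC)[C@]1(C)[C@H]([C@@H](C)C(O[Si](C)(C)C(C)(C)C)=CC1)CO | intermediate
8 | enone: C12 ketone, C13=C14, 10β-CH2OH, 1β- and 11β-Me, 1α-[(R)-CH(OTES)CH=CH2] | C=C[C@@H](O[Si](CC)(CC)CC)[C@]1(C)[C@H]([C@@H](C)C(=O)C=C1)CO | intermediate
9 | 12α-allylic alcohol of 8 (OH trans to 11β-Me) | C=C[C@@H](O[Si](CC)(CC)CC)[C@]1(C)[C@H]([C@@H](C)[C@H](O)C=C1)CO | intermediate
10 | 13α,14α-epoxide of 9 (cis to 12α-OH) | C=C[C@@H](O[Si](CC)(CC)CC)[C@]1(C)[C@H]([C@@H](C)[C@H](O)[C@@H]2O[C@@H]21)CO | intermediate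
11 | C9 aldehyde of 10 (10β-CHO) | C=C[C@@H](O[Si](CC)(CC)CC)[C@]1(C)[C@H]([C@@H](C)[C@H](O)[C@@H]2O[C@@H]21)C=O | intermediate
12 | 12α-triethylsilyl ether of 11 | C=C[C@@H](O[Si](CC)(CC)CC)[C@]1(C)[C@H]([C@@H](C)[C@H](O[Si](CC)(CC)CC)[C@@H]2O[C@@H]21)C=O | intermediate
13 | (9S)-α-hydroxystannane: 12 with CHO converted into (S)-CH(OH)SnBu3 | C=C[C@@H](O[Si](CC)(CC)CC)[C@]1(C)[C@H]([C@@H](C)[C@H](O[Si](CC)(CC)CC)[C@@H]2O[C@@H]21)[C@@H](O)[Sn](CCCC)(CCCC)CCCC | intermediate
14 | fragment A: 2-methoxypropan-2-yl ether of 13, (9S) | C=C[C@@H](O[Si](CC)(CC)CC)[C@]1(C)[C@H]([C@@H](C)[C@H](O[Si](CC)(CC)CC)[C@@H]2O[C@@H]21)[C@@H](OC(C)(C)OC)[Sn](CCCC)(CCCC)CCCC | intermediate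
15 | diethyl D-tartrate, diethyl (2S,3S)-2,3-dihydroxybutanedioate | CCOC(=O)[C@@H](O)[C@H](O)C(=O)OCC | starting material
16 | diethyl (2S,3S)-2-hydroxy-3-[(4-methoxybenzyl)oxy]butanedioate | CCOC(=O)[C@@H](OCc1ccc(OC)cc1)[C@H](O)C(=O)OCC | intermediate
17 | ethyl (2S,3R)-3,4-dihydroxy-2-[(4-methoxybenzyl)oxy]butanoate | CCOC(=O)[C@@H](OCc1ccc(OC)cc1)[C@H](O)CO | intermediate
18 | ethyl (2S)-2-[(4R)-2,2-dimethyl-1,3-dioxolan-4-yl]-2-[(4-methoxybenzyl)oxy]acetate | CCOC(=O)[C@@H](OCc1ccc(OC)cc1)[C@H]1COC(C)(C)O1 | intermediate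
19 | (2S)-2-[(4R)-2,2-dimethyl-1,3-dioxolan-4-yl]-N-methoxy-2-[(4-methoxybenzyl)oxy]-N-methylacetamide | CON(C)C(=O)[C@@H](OCc1ccc(OC)cc1)[C@H]1COC(C)(C)O1 | intermediate
20 | (1S)-1-[(4R)-2,2-dimethyl-1,3-dioxolan-4-yl]-1-[(4-methoxybenzyl)oxy]but-3-en-2-one | C=CC(=O)[C@@H](OCc1ccc(OC)cc1)[C@H]1COC(C)(C)O1 | intermediate
21 | (4R)-4-{(1R)-1-[(4-methoxybenzyl)oxy]-2-methylidenebut-3-en-1-yl}-2,2-dimethyl-1,3-dioxolane | C=CC(=C)[C@@H](OCc1ccc(OC)cc1)[C@H]1COC(C)(C)O1 | intermediate
22 | (2R,3R)-3-[(4-methoxybenzyl)oxy]-4-methylidenehex-5-ene-1,2-diol | C=CC(=C)[C@@H](OCc1ccc(OC)cc1)[C@H](O)CO | intermediate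
23 | (2S,3R)-2-hydroxy-3-[(4-methoxybenzyl)oxy]-4-methylidenehex-5-enal | C=CC(=C)[C@@H](OCc1ccc(OC)cc1)[C@H](O)C=O | intermediate
24 | (2S,3R)-2-hydroxy-3-[(4-methoxybenzyl)oxy]-4-methylidenehex-5-enoic acid | C=CC(=C)[C@@H](OCc1ccc(OC)cc1)[C@H](O)C(=O)O | intermediate
25 | fragment B: (2S,3R)-2-hydroxy-N-methoxy-3-[(4-methoxybenzyl)oxy]-N-methyl-4-methylidenehex-5-enamide | C=CC(=C)[C@@H](OCc1ccc(OC)cc1)[C@H](O)C(=O)N(C)OC | intermediate
26 | (9S)-α-alkoxyorganolithium: 14 with Li in place of SnBu3 | C=C[C@@H](O[Si](CC)(CC)CC)[C@]1(C)[C@H]([C@@H](C)[C@H](O[Si](CC)(CC)CC)[C@@H]2O[C@@H]21)[C@@H](OC(C)(C)OC)[Li] | intermediate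
27 | chloromagnesium alkoxide of 25 | C=CC(=C)[C@@H](OCc1ccc(OC)cc1)[C@H](O[Mg]Cl)C(=O)N(C)OC | intermediate
28 | ketone (6R,7S,9R): C8 ketone joining the fragments, free 7-OH, 6-OPMB, 9-O-(2-methoxypropan-2-yl), 2- and 12-OTES, 13α,14α-epoxide | C=C[C@@H](O[Si](CC)(CC)CC)[C@]1(C)[C@H]([C@@H](C)[C@H](O[Si](CC)(CC)CC)[C@@H]2O[C@@H]21)[C@@H](OC(C)(C)OC)C(=O)[C@@H](O)[C@H](OCc1ccc(OC)cc1)C(=C)C=C | intermediate
29 | O7 2-bromopropanoate of 28 (both epimers at the CHBr carbon) | C=C[C@@H](O[Si](CC)(CC)CC)[C@]1(C)[C@H]([C@@H](C)[C@H](O[Si](CC)(CC)CC)[C@@H]2O[C@@H]21)[C@@H](OC(C)(C)OC)C(=O)[C@@H](OC(=O)C(C)Br)[C@H](OCc1ccc(OC)cc1)C(=C)C=C | intermediate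
30 | samarium enolate of 29 | C=C[C@@H](O[Si](CC)(CC)CC)[C@]1(C)[C@H]([C@@H](C)[C@H](O[Si](CC)(CC)CC)[C@@H]2O[C@@H]21)[C@@H](OC(C)(C)OC)C(=O)[C@@H](OC(O[Sm](I)I)=CC)[C@H](OCc1ccc(OC)cc1)C(=C)C=C | intermediate
31 | γ-lactone triene (6R,7S,8R,9R,17R): 8-hydroxy-17-methyl lactone C19 to O7, C2 vinyl and C5 butadienyl termini | C=C[C@@H](O[Si](CC)(CC)CC)[C@]1(C)[C@H]([C@@H](C)[C@H](O[Si](CC)(CC)CC)[C@@H]2O[C@@H]21)[C@@H](OC(C)(C)OC)[C@]1(O)[C@@H](C)C(=O)O[C@H]1[C@H](OCc1ccc(OC)cc1)C(=C)C=C | intermediate
32 | macrocycle (3Z): ten-membered ring with 2,12-di-OTES, 9-O-(2-methoxypropan-2-yl), 6-OPMB | C=C1/C=C\[C@@H](O[Si](CC)(CC)CC)[C@]2(C)[C@H]([C@@H](C)[C@H](O[Si](CC)(CC)CC)[C@@H]3O[C@@H]32)[C@@H](OC(C)(C)OC)[C@]2(O)[C@@H](C)C(=O)O[C@H]2[C@@H]1OCc1ccc(OC)cc1 | intermediate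
33 | triol: 32 with free 2-, 9- and 12-OH | C=C1/C=C\[C@@H](O)[C@]2(C)[C@H]([C@@H](C)[C@H](O)[C@@H]3O[C@@H]32)[C@@H](O)[C@]2(O)[C@@H](C)C(=O)O[C@H]2[C@@H]1OCc1ccc(OC)cc1 | intermediate
34 | 2,9,12-triacetate of 33 | C=C1/C=C\[C@@H](OC(C)=O)[C@]2(C)[C@H]([C@@H](C)[C@H](OC(C)=O)[C@@H]3O[C@@H]32)[C@@H](OC(C)=O)[C@]2(O)[C@@H](C)C(=O)O[C@H]2[C@@H]1OCc1ccc(OC)cc1 | intermediate
35 | (6R)-allylic alcohol: 34 with free 6-OH | C=C1/C=C\[C@@H](OC(C)=O)[C@]2(C)[C@H]([C@@H](C)[C@H](OC(C)=O)[C@@H]3O[C@@H]32)[C@@H](OC(C)=O)[C@]2(O)[C@@H](C)C(=O)O[C@H]2[C@@H]1O | intermediate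
36 | CNP0274383.2, (6S)-chloride | C=C1/C=C\[C@@H](OC(C)=O)[C@]2(C)[C@H]([C@@H](C)[C@H](OC(C)=O)[C@@H]3O[C@@H]32)[C@@H](OC(C)=O)[C@]2(O)[C@@H](C)C(=O)O[C@H]2[C@H]1Cl | target

**Step count and risks**

Total: 29 steps. Longest linear sequence: 19 steps (steps 1–11, then 22–29); fragment B (steps 12–21) is a separate ten-step branch.

Most likely to fail:

1. Step 25, the ring-closing metathesis. The C2 vinyl group is neopentylic, the ring is ten-membered, and the rigid lactone may hold the two alkenes apart or give E/Z mixtures. Fallback, setting out from 29 and returning at 32: reverse the order of ring formation. Metathesis of the more flexible bromo ester 29 under the step 25 conditions gives the macrocyclic keto bromo ester F6. SmI2 in THF at −78 °C then closes the lactone transannularly to reach 32.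

2. Step 22, the fragment union. A hindered secondary α-alkoxyorganolithium must acylate a hindered amide that carries an adjacent alkoxide. Fallback, setting out from 23 (with 14) and returning at 28: silylate 23 with TMSCl/imidazole to the silylated aldehyde F3. Add organolithium 26 to this far more electrophilic aldehyde to give the C8 carbinol mixture F4. Oxidise with Dess–Martin periodinane/NaHCO3 to the silyloxy ketone F5. Remove the trimethylsilyl group with K2CO3/MeOH at 0 °C, which leaves the triethylsilyl ethers and the ketal intact, to give 28.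

3. Step 2, the catalytic asymmetric Diels–Alder reaction. Enantioselectivity with this trisubstituted enal and 1-substituted silyloxydiene is unproven; if only the sense is wrong, the mirror-image catalyst is used. Fallback, setting out from 2 and 3 and returning at 5: run the cycloaddition with Me2AlCl (CH2Cl2, −78 °C), which gives 4 together with the enantiomeric adduct F1. The catalyst-controlled vinyl transfer of step 3 then converts the pair into 5 and the diastereomeric carbinol F2. F2 is removed by chromatography and the route continues from 5.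

**Further compounds**

F1 | step 2 | enantiomeric adduct (mirror image of 4) | O=C[C@@]1(C)[C@@H]([C@H](C)C(O[Si](C)(C)C(C)(C)C)=CC1)C(=O)OCC
F2 | step 2 | diastereomeric carbinol ((2R) alcohol on the mirror-image ring) | C=C[C@@H](O)[C@@]1(C)[C@@H]([C@H](C)C(O[Si](C)(C)C(C)(C)C)=CC1)C(=O)OCC
F3 | step 22 | silylated aldehyde (C7 trimethylsilyl ether of 23) | C=CC(=C)[C@@H](OCc1ccc(OC)cc1)[C@H](O[Si](C)(C)C)C=O
F4 | step 22 | C8 carbinol mixture (both C8 epimers) | C=C[C@@H](O[Si](CC)(CC)CC)[C@]1(C)[C@H]([C@@H](C)[C@H](O[Si](CC)(CC)CC)[C@@H]2O[C@@H]21)[C@@H](OC(C)(C)OC)C(O)[C@@H](O[Si](C)(C)C)[C@H](OCc1ccc(OC)cc1)C(=C)C=C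
F5 | step 22 | silyloxy ketone (C7 trimethylsilyl ether of 28) | C=C[C@@H](O[Si](CC)(CC)CC)[C@]1(C)[C@H]([C@@H](C)[C@H](O[Si](CC)(CC)CC)[C@@H]2O[C@@H]21)[C@@H](OC(C)(C)OC)C(=O)[C@@H](O[Si](C)(C)C)[C@H](OCc1ccc(OC)cc1)C(=C)C=C
F6 | step 25 | macrocyclic keto bromo ester (3Z) | C=C1/C=C\[C@@H](O[Si](CC)(CC)CC)[C@]2(C)[C@H]([C@@H](C)[C@H](O[Si](CC)(CC)CC)[C@@H]3O[C@@H]32)[C@@H](OC(C)(C)OC)C(=O)[C@@H](OC(=O)C(C)Br)[C@@H]1OCc1ccc(OC)cc1
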